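# Synthesis plan for (+)-miliusane XVII (21) by one-carbon ring expansion of a chiral-pool spirocyclopentanone

## The problem

The target 21 is a 2-oxaspiro[4.5]decane. A γ-lactone (C1, O2, C3, C4) and a 4-acetoxycyclohex-2-enone (C6 ketone, C7=C8, C9 acetate, C10) share the quaternary carbon C5, and C1 carries a (1E,4E)-dienyl chain (C1'–C7') ending in a tertiary alcohol. Three stereocentres have to be set: C1 (R), C5 (R) and C9 (S). C9 lies 1,3 to C5 across the carbocycle and C1 is bonded to C5, so a resident C9 oxygen can steer the face at which C5 is completed and a C1 oxygen can reinforce it, but nothing in the molecule controls C1 itself. The spiro carbon must receive two different carbon arms, with the lactone methylene C4 anti and the carbinol C1 syn to the C9 oxygen.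

Several groups rule out rough treatment:
- the C9 oxygen is a leaving group β or γ to a carbonyl at every stage;
- the allylic C1–O lactone bond and the tertiary allylic carbinol ionise under acid;
- the skipped diene (C3' methylene) slips into conjugation under base;
- an opened lactone uncovers a β-hydroxy ketone that can fragment by retro-aldol cleavage.

The enabling feature is the C6 ketone, flanked by quaternary C5 on one side and by C7 on the other. Removing C7 from the six-membered ring leaves a 2,2-disubstituted 4-oxycyclopentanone, the skeleton of commercial (R)-4-silyloxycyclopent-2-enone with C9 already in place. The open side of that ketone (C8) is where a one-carbon insertion should occur.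

## Retrosynthesis

Atom labels C1–C10 of the target core are kept for every intermediate (C7 is absent before the ring expansion). Side-chain carbons are C1'–C7', counted from the carbon bonded to C1.

**21 ⇒ 20 ⇒ 19.** The acetyl C–O bond at C9 and the two Si–O bonds are cut first. The acetate cannot be carried through the route, because at the cyclopentanone stage the C9 oxygen sits β to the C6 ketone and an ester there would be lost by elimination; a silyl ether is the safer passenger. Diol 20 differs from 21 only by the acetyl group, and the forward step needs no more than the reactivity gap between a secondary allylic and a tertiary hydroxyl. Disilyl enone 19 lets both silyl groups fall in one operation.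

**19 ⇒ 17.** The C7=C8 π bond is removed, leaving ketone 17. C5 has no hydrogen, so 17 can enolise only toward C7 and the position of the alkene is not a selectivity question. Carrying the enone through earlier steps is ruled out, since a diazo reagent would add across it. The forward step must enolise the ketone without touching the lactone methylene C4.

**17 ⇒ 14 + 15.** C7 is excised: the C6–C7 and C7–C8 bonds are cut and C6 is rejoined to C8. This gives spirocyclopentanone 14 and trimethylsilyldiazomethane 15 as the one-carbon donor. No other single-carbon excision leaves a ring that maps onto a chiral-pool cyclopentenone with C9 in place, and any cut at C5 would reopen the quaternary centre. Compound 14 already holds all three stereocentres on a five-membered ring, whose faces the C9 substituent differentiates more reliably than those of a cyclohexanone. The forward reaction must move C8 rather than C5, stop after one insertion, and use a catalyst mild enough for the β-silyloxy ketone and the allylic lactone.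

**14 ⇒ 10 + 11.** The spirolactone is opened at C5–C4 and O2–C3, which leads to enone 10 and methyl bromoacetate 11. The C5 enolate must be formed regiospecifically. Deprotonating a saturated ketone would place the enolate toward C8 and expel the C9 silyloxy group, so the C5=C10 alkene of 10 serves as the latent enolate, released by conjugate hydride addition. The reverse order (haloacetate arm first, aldol last) would place C1 anti to the C9 oxygen, which is the wrong C5 configuration. A methyl ester is preferred to a tert-butyl ester so that the C1 alkoxide closes the lactone in the same flask; an acid-mediated ester cleavage would endanger the allylic C1–O bond. The forward step must alkylate anti to the C9 silyl ether.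

**10 ⇒ 8 + 9.** The C1–C5 bond is cut between the α-carbon of cyclopentenone 9 and the aldehyde carbon of dienal 8 (Morita–Baylis–Hillman). This cut keeps the enone alkene needed in the next step and brings in the whole side chain at once. An aldol of a saturated ketone would lose the regiochemical handle. The forward reaction must set C1 (R) by catalyst control, because C9 is too remote to do it.

**8 ⇒ 7 ⇒ 5.** Oxidation-level adjustment leads to allylic alcohol 7. Cutting the C2'–methyl bond and the bond from C1' to the carbinol carbon gives terminal alkyne 5, by way of alkenylalane 6. A syn methyl–metal addition across a terminal alkyne is the most dependable way to obtain the E trisubstituted alkene; an olefination of a methyl ketone would give geometric mixtures.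

**5 ⇒ 4 ⇒ 3 ⇒ 1 + 2.** The silyl ether is removed to give 4, the E alkene is traced to the propargylic alkyne of diyne 3, and the C–C bond between the two three-carbon units is cut to 2-methylbut-3-yn-2-ol 1 and propargyl bromide 2. The free tertiary hydroxyl of 3 directs the trans reduction to its own alkyne, so the E geometry and the site selectivity come from the same group.

## Roads not taken

**Alternative 1: quinone monoketal ipso-Michael spirolactonisation.**
- The cut: C4–C5.
- Forward key step: LiN(SiMe3)2 converts the C1 acetate of quinone monoketal A1 into its enolate, which adds 5-exo-trig to C5, the substituted β-carbon of the dienone. This gives spirolactone A2 with a C9 enone and a C6 dimethyl ketal.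
- Merits: the quaternary centre and the lactone form in one step from an aromatic precursor. The ring arrives with C7=C8 in place and both carbonyl positions differentiated, so neither a ring expansion nor a dehydrogenation is needed. In step count this road is clearly shorter than the chosen one.
- Weak points: C5 is created by 1,2-induction from C1 alone, on a flat dienone whose two faces differ only through the rotamer preference of the tether. C9 must then be set by reducing a ketone that is 1,3 to C5 with no nearby directing group. Both selectivities are of unknown sense. The base-sensitive monoketal has to survive an ester enolate, and the C6 ketal must later be hydrolysed beside two acid-labile allylic C–O bonds.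
- Comparison: the chosen plan sets against the shorter sequence a C9 centre bought from the chiral pool and a C5 centre formed under matched control by C9 and C1.

**Alternative 2: nitrile oxide cycloaddition as a masked aldol.**
- The cut: C6–C5 and O–C1.
- Forward key step: NaOCl oxidises the aldoxime of open-chain precursor A3 to a nitrile oxide, which adds across the tethered trisubstituted C5=C1 alkene. The six-membered carbocycle and the isoxazoline of A4 close together.
- Merits: the cycloaddition is suprafacial, so the C1/C5 relationship is transcribed from the alkene geometry in a single stereospecific event. In that respect it is better than the chosen plan, which needs two separately controlled steps. A chair-like transition state with the C9 silyloxy group equatorial should also control the ring face.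
- Weak points: the dipolarophile is the inner alkene of a conjugated diene, and the outer alkene competes. The geometrically pure trisubstituted alkene bearing the ester arm is itself a hard target. C9 must be made by asymmetric synthesis in an acyclic chain. The N–O bond must be cleaved reductively in the presence of three alkenes. Lactonisation and the C7=C8 dehydrogenation still remain, so the end game is no shorter.
- Comparison: the chosen plan answers the stereospecificity of this road with a matched, doubly controlled alkylation and a far simpler precursor.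

**Alternative 3: palladium 1,4-oxylactonisation–acetoxylation of a cyclohexa-1,3-diene.**
- The cut: C6–O and C9–OAc.
- Forward key step: Pd(OAc)2 with benzoquinone and LiOAc in acetic acid, without chloride, makes the carboxylic acid of diene A5 attack C6 and delivers acetate to C9 trans to it. This gives the cis-fused lactone A6 with C7=C8 in place.
- Merits: the C9 acetate and the ring alkene are installed directly at their final oxidation level, and the C9/C5 relationship follows from the mechanism. No protecting group at C9, no late dehydrogenation and no final acetylation are needed; here it is better than the chosen plan.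
- Weak points: the lactone closes on the C6 oxygen, not on C1. A translactonisation of uncertain position and an oxidation of the C6 carbinol beside the C9 acetate must follow. The quaternary C5 and C1 must be built enantioselectively on a diene with no resident stereocentre, which is the hardest part of the problem and is left unsolved by the key step. The side-chain alkenes and allylic ethers must also tolerate divalent palladium in acetic acid.
- Comparison: the chosen plan pays three late steps (dehydrogenation, desilylation, acetylation) but creates C5 under the control of a purchased C9 centre.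

Key step: step 8

Assumption: the diol enantiomer that induces the 1R configuration of 10 is the one used in step 6; the first run shows which it is.

## Route

Step 1
Reactants: 1 2-methylbut-3-yn-2-ol; 2 3-bromoprop-1-yne (propargyl bromide)
Product: 3 2-methylhepta-3,6-diyn-2-ol
Conditions: 1 (3 equiv), CuI (10 mol %), Cs2CO3, DMF, rt
Reagents that add atoms: none
Why: Copper-mediated alkynyl–propargyl coupling: the copper acetylide of 1 displaces bromide from 2 at the CH2 carbon to give the skipped diyne. Carbonate is too weak a base to isomerise the 1,4-diyne, and the excess of inexpensive 1 suppresses a second propargylation at the new terminal alkyne.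

Step 2
Reactants: 3 2-methylhepta-3,6-diyn-2-ol
Product: 4 (3E)-2-methylhept-3-en-6-yn-2-ol
Conditions: NaAlH2(OCH2CH2OMe)2 (3 equiv), THF, 0 °C → rt
Reagents that add atoms: none
Why: Hydroxyl-directed trans-hydroalumination of a propargylic alcohol: the alkoxyaluminium hydride delivers hydride only to the triple bond next to the carbinol, and protonolysis of the cyclic alkenylaluminate gives the E alkene. The remote terminal alkyne is only deprotonated and returns on work-up.

Step 3
Reactants: 4 (3E)-2-methylhept-3-en-6-yn-2-ol
Product: 5 triethyl{[(3E)-2-methylhept-3-en-6-yn-2-yl]oxy}silane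
Conditions: Et3SiOTf, 2,6-lutidine, CH2Cl2, −78 → 0 °C
Reagents that add atoms: triethylsilyl trifluoromethanesulfonate, CC[Si](CC)(CC)OS(=O)(=O)C(F)(F)F
Why: A silyl triflate with a hindered pyridine base is the standard silylation of a tertiary alcohol. The ether masks the carbinol through the organoaluminium, enolate and Lewis-acid steps and is removed together with the C9 silyl ether at the end.

Step 4
Reactants: 5 triethyl{[(3E)-2-methylhept-3-en-6-yn-2-yl]oxy}silane
Product: 7 (2E,5E)-3,7-dimethyl-7-(triethylsilyloxy)octa-2,5-dien-1-ol, via alkenyldimethylalane 6 (not isolated)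
Conditions: AlMe3, Cp2ZrCl2 (20 mol %), CH2Cl2, 0 °C → rt; then n-BuLi, (CH2O)n, THF, −78 °C → rt
Reagents that add atoms: trimethylaluminium, C[Al](C)C; formaldehyde (as paraformaldehyde), C=O
Why: Zirconium-catalysed carboalumination (Negishi) adds methyl and aluminium syn across the terminal alkyne with aluminium on the terminal carbon, which fixes the E geometry of the future C1'=C2' alkene. The derived aluminate adds to formaldehyde with retention to give the allylic alcohol.

Step 5
Reactants: 7 (2E,5E)-3,7-dimethyl-7-(triethylsilyloxy)octa-2,5-dien-1-ol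
Product: 8 (2E,5E)-3,7-dimethyl-7-(triethylsilyloxy)octa-2,5-dienal
Conditions: MnO2, CH2Cl2, rt
Reagents that add atoms: none
Why: MnO2 oxidises the primary allylic alcohol to the enal under neutral, non-enolising conditions, so neither the alkene geometry nor the skipped diene should be disturbed.

Step 6
Reactants: 8 (2E,5E)-3,7-dimethyl-7-(triethylsilyloxy)octa-2,5-dienal; 9 (4R)-4-(tert-butyldimethylsilyloxy)cyclopent-2-en-1-one
Product: 10 (4R)-4-(tert-butyldimethylsilyloxy)-2-[(1R,2E,5E)-1-hydroxy-3,7-dimethyl-7-(triethylsilyloxy)octa-2,5-dien-1-yl]cyclopent-2-en-1-one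
Conditions: 9 (2 equiv), PEt3 (1 equiv), 3,3'-bis(3,5-dimethylphenyl)-5,5',6,6',7,7',8,8'-octahydro-1,1'-bi-2-naphthol (10 mol %, the enantiomer that delivers 10), THF, −10 °C
Reagents that add atoms: none
Why: Morita–Baylis–Hillman reaction: PEt3 adds to C10 of 9 anti to the silyl ether, the phosphonium enolate attacks the aldehyde carbon of 8 through C5, and proton transfer with loss of the phosphine restores the enone. The new C1 stereocentre (R) is set by the chiral Brønsted acid, which stays hydrogen-bonded to the enolate oxygen in the aldol step and selects the aldehyde face (catalyst control, C9 being remote). The β,β-disubstituted enal is a poor conjugate acceptor, so only 1,2-addition is expected.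

Step 7
Reactants: 10 (4R)-4-(tert-butyldimethylsilyloxy)-2-[(1R,2E,5E)-1-hydroxy-3,7-dimethyl-7-(triethylsilyloxy)octa-2,5-dien-1-yl]cyclopent-2-en-1-one; 11 methyl bromoacetate
Product: 14 (1R,5R,8S)-8-(tert-butyldimethylsilyloxy)-1-[(1E,4E)-2,6-dimethyl-6-(triethylsilyloxy)hepta-1,4-dien-1-yl]-2-oxaspiro[4.4]nonane-3,6-dione, via dilithium alkoxide enolate 12 (not isolated), via lithium alkoxide keto ester 13 (not isolated)
Conditions: LiN(SiMe3)2 (1.0 equiv), THF, −78 °C; LiBH(s-Bu)3 (1.05 equiv), −78 °C; then 11 (1.5 equiv), DMPU, −78 → −20 °C; AcOH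
Reagents that add atoms: none
Why: Conjugate hydride addition to the alkoxide of 10 gives the C5=C6 enolate 12 regiospecifically (reductive alkylation of an enone), the only access to this enolate that keeps base away from C8 and the C9 silyloxy leaving group. Alkylation by 11 sets C5 (R): the lithium chelate between enolate oxygen and C1 alkoxide holds the dienyl group of C1 on the face of the C9 silyl ether, so the electrophile enters from the opposite face, anti to both (Fráter–Seebach-type control, matched with the ring substituent). The C1 alkoxide of 13 then closes the γ-lactone on the methyl ester (5-exo-trig acyl substitution), which forms O2–C3 without touching the allylic C1–O bond and removes the aldolate before it can fragment.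

Step 8
Reactants: 14 (1R,5R,8S)-8-(tert-butyldimethylsilyloxy)-1-[(1E,4E)-2,6-dimethyl-6-(triethylsilyloxy)hepta-1,4-dien-1-yl]-2-oxaspiro[4.4]nonane-3,6-dione; 15 (diazomethyl)trimethylsilane (trimethylsilyldiazomethane)
Product: 17 (1R,5R,9R)-9-(tert-butyldimethylsilyloxy)-1-[(1E,4E)-2,6-dimethyl-6-(triethylsilyloxy)hepta-1,4-dien-1-yl]-2-oxaspiro[4.5]decane-3,6-dione, via C7-trimethylsilyl ketone 16 (not isolated)
Conditions: 15 (1.5 equiv), Sc(OTf)3 (10 mol %), CH2Cl2, −78 → 0 °C; then H2O, SiO2, CH2Cl2, rt
Reagents that add atoms: none
Why: Trivalent scandium activates the C6 ketone, the nucleophilic diazo carbon of 15 adds to it, and loss of N2 from the diazonium alkoxide is coupled to a 1,2-shift of C8, so the new carbon enters between C6 and C8 as C7 (C6–C7 and C7–C8 formed, C6–C8 broken) and the C7-silyl ketone 16 results. The closest known reaction type is the Sc(OTf)3-catalysed homologation of cycloalkanones with trimethylsilyldiazomethane, a Lewis-acid variant of the Tiffeneau–Demjanov and diazoalkane ring expansions. The six-membered ring arises by enlargement of the five-membered ketone through this 1,2-shift and not by a new cyclisation, so no ring-closure mode has to be met. No lasting stereocentre is created: C7 of 16 is a transient epimeric centre erased on protodesilylation with wet silica, and C1, C5 and C9 take no part, the migrating C8 being a methylene. The selectivity needed is migration of C8 over C5; only the rotamer with N2 anti to C8 lets the Me3Si group avoid a gauche contact with the fully substituted C5, and the catalysed process is known to move the less substituted α-carbon. The ketone reacts in preference to the lactone carbonyl, which does not homologate, and the alkenes are inert because no metal carbene is formed. The bulky silyl group beside the new carbonyl, with quaternary C5 on the other side, should stop a second insertion. Low temperature and a catalytic amount of Lewis acid are chosen to spare the β-silyloxy ketone, the allylic C1–O bond and the tertiary allylic silyl ether.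

Step 9
Reactants: 17 (1R,5R,9R)-9-(tert-butyldimethylsilyloxy)-1-[(1E,4E)-2,6-dimethyl-6-(triethylsilyloxy)hepta-1,4-dien-1-yl]-2-oxaspiro[4.5]decane-3,6-dione
Product: 19 (1R,5R,9S)-9-(tert-butyldimethylsilyloxy)-1-[(1E,4E)-2,6-dimethyl-6-(triethylsilyloxy)hepta-1,4-dien-1-yl]-2-oxaspiro[4.5]dec-7-ene-3,6-dione, via trimethylsilyl enol ether 18 (not isolated)
Conditions: LiN(SiMe3)2, Me3SiCl, THF, −78 °C; then Pd(OAc)2 (1.1 equiv), MeCN, rt
Reagents that add atoms: none
Why: Kinetic deprotonation can occur only at C7 of the ketone (C5 is quaternary and the lactone methylene is markedly less acidic), and the internal silyl quench gives enol ether 18. Saegusa–Ito oxidation (palladium enolate, β-hydride elimination from C8) then gives the C7=C8 enone without affecting C9.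

Step 10
Reactants: 19 (1R,5R,9S)-9-(tert-butyldimethylsilyloxy)-1-[(1E,4E)-2,6-dimethyl-6-(triethylsilyloxy)hepta-1,4-dien-1-yl]-2-oxaspiro[4.5]dec-7-ene-3,6-dione
Product: 20 (1R,5R,9S)-9-hydroxy-1-[(1E,4E)-6-hydroxy-2,6-dimethylhepta-1,4-dien-1-yl]-2-oxaspiro[4.5]dec-7-ene-3,6-dione
Conditions: HF·pyridine, pyridine, THF, 0 °C → rt
Reagents that add atoms: none
Why: Fluoride cleaves the secondary tert-butyldimethylsilyl ether and the tertiary triethylsilyl ether. The pyridine-buffered reagent is not basic enough to open the lactone or eliminate the C9 oxygen, and not acidic enough to ionise the allylic C–O bonds.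

Step 11
Reactants: 20 (1R,5R,9S)-9-hydroxy-1-[(1E,4E)-6-hydroxy-2,6-dimethylhepta-1,4-dien-1-yl]-2-oxaspiro[4.5]dec-7-ene-3,6-dione
Product: 21 (1R,5R,9S)-1-[(1E,4E)-6-hydroxy-2,6-dimethylhepta-1,4-dien-1-yl]-3,6-dioxo-2-oxaspiro[4.5]dec-7-en-9-yl acetate, (+)-miliusane XVII
Conditions: Ac2O, pyridine, 4-(dimethylamino)pyridine (cat.), CH2Cl2, 0 °C
Reagents that add atoms: acetic anhydride, CC(=O)OC(C)=O
Why: Acylation of the secondary allylic C9 hydroxyl. The tertiary carbinol is too hindered to be acetylated under these mild conditions, and C9 keeps its configuration because its C–O bond is not touched.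

## Compound list

1 | 2-methylbut-3-yn-2-ol | CC(C)(O)C#C | starting material
2 | 3-bromoprop-1-yne (propargyl bromide) | BrCC#C | starting material
3 | 2-methylhepta-3,6-diyn-2-ol | CC(C)(O)C#CCC#C | intermediate
4 | (3E)-2-methylhept-3-en-6-yn-2-ol | CC(C)(O)/C=C/CC#C | intermediate
5 | triethyl{[(3E)-2-methylhept-3-en-6-yn-2-yl]oxy}silane | CC[Si](CC)(CC)OC(C)(C)/C=C/CC#C | intermediate
6 | [(1E,4E)-2,6-dimethyl-6-(triethylsilyloxy)hepta-1,4-dien-1-yl]dimethylalane | C[Al](C)/C=C(\C)C/C=C/C(C)(C)O[Si](CC)(CC)CC | intermediate (not isolated)
7 | (2E,5E)-3,7-dimethyl-7-(triethylsilyloxy)octa-2,5-dien-1-ol | OC/C=C(\C)C/C=C/C(C)(C)O[Si](CC)(CC)CC | intermediate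
8 | (2E,5E)-3,7-dimethyl-7-(triethylsilyloxy)octa-2,5-dienal | O=C/C=C(\C)C/C=C/C(C)(C)O[Si](CC)(CC)CC | intermediate
9 | (4R)-4-(tert-butyldimethylsilyloxy)cyclopent-2-en-1-one | O=C1C=C[C@H](O[Si](C)(C)C(C)(C)C)C1 | starting material
10 | (4R)-4-(tert-butyldimethylsilyloxy)-2-[(1R,2E,5E)-1-hydroxy-3,7-dimethyl-7-(triethylsilyloxy)octa-2,5-dien-1-yl]cyclopent-2-en-1-one | CC(C)(C)[Si](C)(C)O[C@@H]1CC(=O)C([C@H](O)/C=C(\C)C/C=C/C(C)(C)O[Si](CC)(CC)CC)=C1 | intermediate
11 | methyl bromoacetate | COC(=O)CBr | starting material
12 | dilithium C1-alkoxide C5=C6 enolate formed from 10 by 1,4-hydride addition | CC(C)(C)[Si](C)(C)O[C@@H]1CC(O[Li])=C([C@H](O[Li])/C=C(\C)C/C=C/C(C)(C)O[Si](CC)(CC)CC)C1 | intermediate (not isolated)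
13 | lithium C1-alkoxide of methyl 2-[(1R,4S)-4-(tert-butyldimethylsilyloxy)-1-[(1R,2E,5E)-1-hydroxy-3,7-dimethyl-7-(triethylsilyloxy)octa-2,5-dien-1-yl]-2-oxocyclopentyl]acetate | CC(C)(C)[Si](C)(C)O[C@@H]1CC(=O)[C@](CC(=O)OC)([C@H](O[Li])/C=C(\C)C/C=C/C(C)(C)O[Si](CC)(CC)CC)C1 | intermediate (not isolated)
14 | (1R,5R,8S)-8-(tert-butyldimethylsilyloxy)-1-[(1E,4E)-2,6-dimethyl-6-(triethylsilyloxy)hepta-1,4-dien-1-yl]-2-oxaspiro[4.4]nonane-3,6-dione | CC(C)(C)[Si](C)(C)O[C@@H]1CC(=O)[C@@]2(CC(=O)O[C@@H]2/C=C(\C)C/C=C/C(C)(C)O[Si](CC)(CC)CC)C1 | intermediate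
15 | (diazomethyl)trimethylsilane (trimethylsilyldiazomethane) | C[Si](C)(C)C=[N+]=[N-] | starting material
16 | (1R,5R,9S)-9-(tert-butyldimethylsilyloxy)-1-[(1E,4E)-2,6-dimethyl-6-(triethylsilyloxy)hepta-1,4-dien-1-yl]-7-(trimethylsilyl)-2-oxaspiro[4.5]decane-3,6-dione (C7 epimers) | CC(C)(C)[Si](C)(C)O[C@@H]1CC([Si](C)(C)C)C(=O)[C@@]2(CC(=O)O[C@@H]2/C=C(\C)C/C=C/C(C)(C)O[Si](CC)(CC)CC)C1 | intermediate (not isolated)
17 | (1R,5R,9R)-9-(tert-butyldimethylsilyloxy)-1-[(1E,4E)-2,6-dimethyl-6-(triethylsilyloxy)hepta-1,4-dien-1-yl]-2-oxaspiro[4.5]decane-3,6-dione | CC(C)(C)[Si](C)(C)O[C@@H]1CCC(=O)[C@@]2(CC(=O)O[C@@H]2/C=C(\C)C/C=C/C(C)(C)O[Si](CC)(CC)CC)C1 | intermediate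
18 | (1R,5R,9R)-9-(tert-butyldimethylsilyloxy)-1-[(1E,4E)-2,6-dimethyl-6-(triethylsilyloxy)hepta-1,4-dien-1-yl]-6-(trimethylsilyloxy)-2-oxaspiro[4.5]dec-6-en-3-one | CC(C)(C)[Si](C)(C)O[C@@H]1CC=C(O[Si](C)(C)C)[C@@]2(CC(=O)O[C@@H]2/C=C(\C)C/C=C/C(C)(C)O[Si](CC)(CC)CC)C1 | intermediate (not isolated)
19 | (1R,5R,9S)-9-(tert-butyldimethylsilyloxy)-1-[(1E,4E)-2,6-dimethyl-6-(triethylsilyloxy)hepta-1,4-dien-1-yl]-2-oxaspiro[4.5]dec-7-ene-3,6-dione | CC(C)(C)[Si](C)(C)O[C@@H]1C=CC(=O)[C@@]2(CC(=O)O[C@@H]2/C=C(\C)C/C=C/C(C)(C)O[Si](CC)(CC)CC)C1 | intermediate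
20 | (1R,5R,9S)-9-hydroxy-1-[(1E,4E)-6-hydroxy-2,6-dimethylhepta-1,4-dien-1-yl]-2-oxaspiro[4.5]dec-7-ene-3,6-dione | O[C@@H]1C=CC(=O)[C@@]2(CC(=O)O[C@@H]2/C=C(\C)C/C=C/C(C)(C)O)C1 | intermediate
21 | (1R,5R,9S)-1-[(1E,4E)-6-hydroxy-2,6-dimethylhepta-1,4-dien-1-yl]-3,6-dioxo-2-oxaspiro[4.5]dec-7-en-9-yl acetate, (+)-miliusane XVII | CC(=O)O[C@@H]1C=CC(=O)[C@@]2(CC(=O)O[C@@H]2/C=C(\C)C/C=C/C(C)(C)O)C1 | target

## Step count and least certain steps

Total step count: 11. Longest linear sequence: 11 steps (1 and 2 to 21; 9, 11 and 15 enter as purchased materials).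

**Step 8 (key step).** The most likely failures are:
- migration of the quaternary C5 in competition with C8, or no reaction at a ketone crowded by the spiro centre;
- scandium-triggered ionisation of the allylic C1–O lactone bond or of the tertiary allylic silyl ether;
- β-elimination of the C9 silyloxy group.

The fallback makes the same three bond changes by the siloxycyclopropane route and sets out from 14. Silylation with internal quench (LiN(SiMe3)2, Me3SiCl, −78 °C) should give the C6–C8 trimethylsilyl enol ether F1. Simmons–Smith cyclopropanation (Et2Zn, CH2I2) of this electron-rich alkene should give the siloxycyclopropane F2. FeCl3 in DMF should cleave the internal C6–C8 bond to the ring-enlarged 8-chloro ketone F3, and NaOAc in MeOH should eliminate HCl. The sequence comes back to the route at enone 19, bypassing 17.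

**Step 6.** The electron-rich, β,β-disubstituted enal 8 may react too slowly in the aldol step. The temporary phosphonium centre at C10, placed anti to the silyl ether, may impose a substrate bias that erodes catalyst control at C1. The phosphine may also induce loss of silanol from 9. The fallback sets out from 9. Iodination (I2, pyridine) should give the 2-iodoenone F4, and a Nozaki–Hiyama–Kishi coupling with 8 (CrCl2, NiCl2 cat., DMSO), which is neutral and tolerant of enals, should give 10 together with its C1 epimer F5. After chromatographic separation, F5 would be inverted by Mitsunobu esterification (4-nitrobenzoic acid, PPh3, diisopropyl azodicarboxylate) to the 4-nitrobenzoate F6, and mild methanolysis (K2CO3, MeOH, 0 °C) comes back to the route at 10.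

**Step 7.** Hydride may be delivered 1,2 instead of 1,4 at the cyclopentenone. Alkylation of the hindered, borane-complexed tetrasubstituted enolate may be slow enough for proton transfer to the C8 side and loss of the C9 silyloxy group, and the aldolate 13 may fragment before it lactonises. The fallback sets out from 10. Silylation (Me3SiCl, imidazole) should give the C1 trimethylsilyl ether F7. Copper-hydride-catalysed 1,4-hydrosilylation ([(Ph3P)CuH]6 cat., PhMe2SiH, toluene) should give the regiodefined silyl enol ether F8. MeLi in THF should release the lithium enolate, which is alkylated with 11 to the keto ester F9. Citric acid in MeOH should remove the trimethylsilyl group, and the freed C1 hydroxyl lactonises, which comes back to the route at 14.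

**Step 9.** Divalent palladium may isomerise or oxidise the skipped diene at its doubly allylic methylene, or turnover at the hindered enol ether may be incomplete. The fallback sets out from 17. Enolate selenation (LiN(SiMe3)2, then PhSeCl, −78 °C) should give the 7-phenylselanyl ketone F10, and oxidation with H2O2 in the presence of pyridine at 0 °C followed by syn-elimination of the selenoxide comes back to the route at 19.

**Step 2.** The basic hydride reagent may cause prototropic isomerisation of the skipped diyne to allenes or conjugated enynes before or after reduction. The fallback sets out from 1 and introduces the alkyne only after the E alkene exists. The dianion of 1 (n-BuLi, 2 equiv) with paraformaldehyde should give 4-methylpent-2-yne-1,4-diol F11. The same hydride reduction, now on a simple propargylic diol, should give (2E)-4-methylpent-2-ene-1,4-diol F12. CBr4 and PPh3 should convert only the primary allylic hydroxyl into the bromide (3E)-5-bromo-2-methylpent-3-en-2-ol F13. CuBr-catalysed coupling with HC≡CMgBr comes back to the route at 4.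

## Further compounds

F1 | step 8 | (1R,5R,8S)-8-(tert-butyldimethylsilyloxy)-1-[(1E,4E)-2,6-dimethyl-6-(triethylsilyloxy)hepta-1,4-dien-1-yl]-6-(trimethylsilyloxy)-2-oxaspiro[4.4]non-6-en-3-one | CC(C)(C)[Si](C)(C)O[C@@H]1C=C(O[Si](C)(C)C)[C@@]2(CC(=O)O[C@@H]2/C=C(\C)C/C=C/C(C)(C)O[Si](CC)(CC)CC)C1
F2 | step 8 | siloxycyclopropane of F1, a methylene bridging C6 and C8 (configuration at C6 and C8 not assigned) | CC(C)(C)[Si](C)(C)O[C@@H]1C3CC3(O[Si](C)(C)C)[C@@]2(CC(=O)O[C@@H]2/C=C(\C)C/C=C/C(C)(C)O[Si](CC)(CC)CC)C1
F3 | step 8 | (1R,5R)-9-(tert-butyldimethylsilyloxy)-8-chloro-1-[(1E,4E)-2,6-dimethyl-6-(triethylsilyloxy)hepta-1,4-dien-1-yl]-2-oxaspiro[4.5]decane-3,6-dione (C8 epimers, C9 as in 17) | CC(C)(C)[Si](C)(C)O[C@@H]1C(Cl)CC(=O)[C@@]2(CC(=O)O[C@@H]2/C=C(\C)C/C=C/C(C)(C)O[Si](CC)(CC)CC)C1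
F4 | step 6 | (4R)-4-(tert-butyldimethylsilyloxy)-2-iodocyclopent-2-en-1-one | CC(C)(C)[Si](C)(C)O[C@@H]1CC(=O)C(I)=C1
F5 | step 6 | (4R)-4-(tert-butyldimethylsilyloxy)-2-[(1S,2E,5E)-1-hydroxy-3,7-dimethyl-7-(triethylsilyloxy)octa-2,5-dien-1-yl]cyclopent-2-en-1-one | CC(C)(C)[Si](C)(C)O[C@@H]1CC(=O)C([C@@H](O)/C=C(\C)C/C=C/C(C)(C)O[Si](CC)(CC)CC)=C1
F6 | step 6 | (1R,2E,5E)-1-[(3R)-3-(tert-butyldimethylsilyloxy)-5-oxocyclopent-1-en-1-yl]-3,7-dimethyl-7-(triethylsilyloxy)octa-2,5-dien-1-yl 4-nitrobenzoate | CC(C)(C)[Si](C)(C)O[C@@H]1CC(=O)C([C@H](OC(=O)c2ccc(cc2)[N+](=O)[O-])/C=C(\C)C/C=C/C(C)(C)O[Si](CC)(CC)CC)=C1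
F7 | step 7 | (4R)-4-(tert-butyldimethylsilyloxy)-2-[(1R,2E,5E)-3,7-dimethyl-7-(triethylsilyloxy)-1-(trimethylsilyloxy)octa-2,5-dien-1-yl]cyclopent-2-en-1-one | CC(C)(C)[Si](C)(C)O[C@@H]1CC(=O)C([C@H](O[Si](C)(C)C)/C=C(\C)C/C=C/C(C)(C)O[Si](CC)(CC)CC)=C1
F8 | step 7 | dimethylphenylsilyl enol ether (C5=C6) of 1,4-reduced F7 | CC(C)(C)[Si](C)(C)O[C@@H]1CC(O[Si](C)(C)c2ccccc2)=C([C@H](O[Si](C)(C)C)/C=C(\C)C/C=C/C(C)(C)O[Si](CC)(CC)CC)C1
F9 | step 7 | methyl 2-[(1R,4S)-4-(tert-butyldimethylsilyloxy)-1-[(1R,2E,5E)-3,7-dimethyl-7-(triethylsilyloxy)-1-(trimethylsilyloxy)octa-2,5-dien-1-yl]-2-oxocyclopentyl]acetate | CC(C)(C)[Si](C)(C)O[C@@H]1CC(=O)[C@](CC(=O)OC)([C@H](O[Si](C)(C)C)/C=C(\C)C/C=C/C(C)(C)O[Si](CC)(CC)CC)C1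
F10 | step 9 | 7-(phenylselanyl) derivative of 17 (C7 epimers) | CC(C)(C)[Si](C)(C)O[C@@H]1CC([Se]c3ccccc3)C(=O)[C@@]2(CC(=O)O[C@@H]2/C=C(\C)C/C=C/C(C)(C)O[Si](CC)(CC)CC)C1
F11 | step 2 | 4-methylpent-2-yne-1,4-diol | CC(C)(O)C#CCO
F12 | step 2 | (2E)-4-methylpent-2-ene-1,4-diol | CC(C)(O)/C=C/CO
F13 | step 2 | (3E)-5-bromo-2-methylpent-3-en-2-ol | CC(C)(O)/C=C/CBr
A1 | alternative 1 | (1R,2E,5E)-1-(6,6-dimethoxy-3-oxocyclohexa-1,4-dien-1-yl)-7-hydroxy-3,7-dimethylocta-2,5-dien-1-yl acetate | COC1(OC)C=CC(=O)C=C1[C@H](OC(C)=O)/C=C(\C)C/C=C/C(C)(C)O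
A2 | alternative 1 | (1R,5R)-1-[(1E,4E)-6-hydroxy-2,6-dimethylhepta-1,4-dien-1-yl]-6,6-dimethoxy-2-oxaspiro[4.5]dec-7-ene-3,9-dione | O=C1C=CC(OC)(OC)[C@@]2(CC(=O)O[C@@H]2/C=C(\C)C/C=C/C(C)(C)O)C1
A3 | alternative 2 | methyl (3E,5E,8E)-3-[(2R)-2-(tert-butyldimethylsilyloxy)-5-(hydroxyimino)pentyl]-10-hydroxy-6,10-dimethylundeca-3,5,8-trienoate | ON=CCC[C@@H](O[Si](C)(C)C(C)(C)C)C/C(CC(=O)OC)=C\C=C(/C)C/C=C/C(C)(C)O
A4 | alternative 2 | methyl 2-[(3R,3aS,5R)-5-(tert-butyldimethylsilyloxy)-3-[(1E,4E)-6-hydroxy-2,6-dimethylhepta-1,4-dien-1-yl]-3,3a,4,5,6,7-hexahydro-2,1-benzoxazol-3a-yl]acetate | CC(C)(C)[Si](C)(C)O[C@@H]1CCC2=NO[C@H](/C=C(\C)C/C=C/C(C)(C)O)[C@]2(CC(=O)OC)C1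
A5 | alternative 3 | 2-[(1S)-1-[(1R,2E,5E)-1-(tert-butyldimethylsilyloxy)-7-hydroxy-3,7-dimethylocta-2,5-dien-1-yl]cyclohexa-2,4-dien-1-yl]acetic acid | OC(=O)C[C@]1(CC=CC=C1)[C@H](O[Si](C)(C)C(C)(C)C)/C=C(\C)C/C=C/C(C)(C)O
A6 | alternative 3 | (3aS,5S,7aR)-3a-[(1R,2E,5E)-1-(tert-butyldimethylsilyloxy)-7-hydroxy-3,7-dimethylocta-2,5-dien-1-yl]-2-oxo-2,3,3a,4,5,7a-hexahydro-1-benzofuran-5-yl acetate | CC(=O)O[C@@H]1C=C[C@H]2OC(=O)C[C@]2(C1)[C@H](O[Si](C)(C)C(C)(C)C)/C=C(\C)C/C=C/C(C)(C)O
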